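**Plan** (gibberellane numbering: ring A = C1–C5, C10; ring B = C5, C6, C8, C9, C10; ring C = C8, C9, C11–C14; ring D = C8, C14, C13, C16, C15; C7 on C6, C18 and C19 on C4, C20 on C10, C17 on C16)
Cuts: ring A at C3–C4 (Dieckmann), then C4–C18, C10–C1 (Michael), C10–C20 (Wittig) and C5–C4 (enolate alkylation); ring D at C13–C16 (ketyl–alkyne); ring C at C8–C14 and C9–C11 ([4+2]).
Enabling feature: ring C has one oxygen only, at C13, 1,3 to quaternary C8 and 1,4 to C9, and C9 sits next to C10, which can be a ketone. This is the pattern a 1-amino-3-siloxybutadiene (C11–C14) leaves on a ring B cyclopentenone (C10=O, C8=C9).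
Forward order: ring B (chiral 3-propargylcyclopentenone) → ring C (Diels–Alder) → ring D (SmI2) → ring A (C5 alkylation, C10 homologation, Michael, Dieckmann) → C18, C3–OH, C7 acid, deprotection.
Stereochemistry: C6 from a RAMP-hydrazone alkylation; C8/C9 from diene approach anti to the C6 side chain; C13 from the bridge geometry; C5 and C10 from attack anti to vicinal substituents; C4 from methylation anti to the axial C10 group; C3 from equatorial hydride attack.

Key step: step 6

Remark: centres formed without control and erased in the next operation (carbinol carbon of 8 and 9, enol ether geometry of 21, C10 of 22) are left undefined in the SMILES; metal enolates, alkoxides, azaenolates and ketyls are treated as transient species of their step.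

**Step 1**
Reactants: 1 1,4-dioxaspiro[4.4]nonan-7-one; 2 (R)-1-amino-2-(methoxymethyl)pyrrolidine (RAMP)
Product: 3 RAMP hydrazone of 1
Conditions: 2 (1.05 equiv), cyclohexane, reflux, Dean–Stark
Reagents that add atoms: none
Why: Neutral condensation of the ketone with the N-aminopyrrolidine gives the hydrazone and leaves the β-ketal untouched (hydrazone formation).

**Step 2**
Reactants: 3 RAMP hydrazone of 1; 4 (triisopropylsilyloxy)methyl chloride
Product: 5 RAMP hydrazone of ketone 6
Conditions: LiN(i-Pr)2, THF, 0 °C; then 4, −100 → −78 °C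
Reagents that add atoms: none
Why: In this Enders RAMP-hydrazone alkylation the base should deprotonate the methylene remote from the ketal, and the α-chloro ether (same class as BOMCl or SEMCl) attacks the chelated azaenolate on the face left open by the methoxymethyl arm, which sets C6 (R in ketone 6).

**Step 3**
Reactants: 5 RAMP hydrazone of ketone 6
Product: 6 (R)-8-[(triisopropylsilyloxy)methyl]-1,4-dioxaspiro[4.4]nonan-7-one
Conditions: O3, CH2Cl2, −78 °C; N2 purge
Reagents that add atoms: ozone, [O-][O+]=O
Why: Ozone cleaves the C=N bond to ketone and N-nitrosamine at low temperature without epimerising the α-centre or touching ketal and silyl ether (oxidative hydrazone cleavage).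

**Step 4**
Reactants: 6 (R)-8-[(triisopropylsilyloxy)methyl]-1,4-dioxaspiro[4.4]nonan-7-one; 7 propargyl bromide
Product: 8 (8R)-7-(prop-2-yn-1-yl)-8-[(triisopropylsilyloxy)methyl]-1,4-dioxaspiro[4.4]nonan-7-ol (both C7 epimers)
Conditions: 7, Zn dust, THF, 0 → 25 °C; then H2O
Reagents that add atoms: none
Why: Barbier propargylation: the allenylzinc bromide formed in the flask adds by SE2′ to give the homopropargylic tertiary alcohol, and the weakly basic organozinc spares the α-stereocentre and the β-ketal.

**Step 5**
Reactants: 8 homopropargylic tertiary alcohol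
Product: 10 (S)-3-(prop-2-yn-1-yl)-4-[(triisopropylsilyloxy)methyl]cyclopent-2-en-1-one, via beta-hydroxy ketone 9 (not isolated)
Conditions: 1 M HCl, THF, 25 → 40 °C
Reagents that add atoms: water, O
Why: Ketal hydrolysis frees the C10 ketone and the tertiary aldol-type alcohol then dehydrates through the enol to the conjugated enone; C6 is not α to a carbonyl at any stage, so mild acid should not racemise it.

**Step 6**
Reactants: 10 (S)-3-(prop-2-yn-1-yl)-4-[(triisopropylsilyloxy)methyl]cyclopent-2-en-1-one; 11 (E)-1-(dimethylamino)-3-(tert-butyldimethylsilyloxy)buta-1,3-diene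
Product: 14 cis-fused enedione (ring B C10 ketone; ring C C11=C12–C13=O; C8 propargyl cis to H-9 and to the C6 CH2OTIPS group), via endo cycloadduct 12 (not isolated), via beta-amino diketone 13 (not isolated)
Conditions: 11 (3 equiv), CH2Cl2, 12 kbar, 25 °C; then 1 M HCl, THF, 0 °C
Reagents that add atoms: none
Why: The electron-rich aminosiloxydiene and the enone combine in a concerted, asynchronous normal-demand [4+2] cycloaddition, the closest known type being the Diels–Alder reaction of 1-amino-3-siloxybutadienes with cyclic enones; pressure is applied because the β,β-disubstituted dienophile is slow and the activation volume is strongly negative. Ring C closes by cycloaddition, with both σ-bonds (C8–C14 and C9–C11) formed suprafacially on the diene and on the C8=C9 bond. C8 and C9 arise together: their cis relationship follows from the suprafacial addition, their absolute sense from C6, whose CH2OTIPS group shields one face so that the diene adds anti to it; the transient C11 centre follows the endo rule and is erased. The step needs regio-, facial and chemoselectivity: the large HOMO coefficient at the diene CH2 terminus (C14) pairs with the enone β-carbon C8, the stereocentre next to C8 fixes the face, and the unactivated terminal alkyne does not compete as dienophile. Cold dilute HCl then hydrolyses the silyl enol ether and expels dimethylamine by β-elimination to give the C11=C12 enone, leaving the TIPS ether in place.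

**Step 7**
Reactants: 14 cis-fused enedione
Product: 15 hydroxy ketone (C10–OH; saturated C13 ketone; C8 propargyl)
Conditions: LiBH(s-Bu)3 (2.3 equiv), THF, −78 °C; then H2O
Reagents that add atoms: none
Why: The hindered borohydride reduces the saturated cyclopentanone 1,2 and the β-unsubstituted cyclohexenone 1,4 (conjugate reduction), so C13 is held as an enolate until work-up; the new C10 carbinol (drawn for hydride attack anti to C11) is erased in step 9.

**Step 8**
Reactants: 15 hydroxy ketone
Product: 16 tricyclic diol (C10–OH; bridgehead C13–OH; C16=C17 methylene)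
Conditions: SmI2 (3 equiv), HMPA, t-BuOH, THF, 0 → 25 °C
Reagents that add atoms: none
Why: Ketyl–alkyne reductive cyclisation: the C13 ketyl adds 5-exo-dig to C16, the vinyl radical is reduced and protonated to the exocyclic methylene, and C13 can only adopt the configuration allowed by the bicyclo[3.2.1]octane bridge from C8.

**Step 9**
Reactants: 16 tricyclic diol
Product: 17 tricyclic C10 ketone (bridgehead C13–OH; C16=C17 methylene; C6 CH2OTIPS)
Conditions: Dess–Martin periodinane, NaHCO3, CH2Cl2, 25 °C
Reagents that add atoms: none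
Why: Dess–Martin oxidation converts the secondary C10 alcohol to the ketone, while the tertiary bridgehead alcohol cannot be oxidised.

**Step 10**
Reactants: 17 tricyclic C10 ketone; 18 tert-butyl bromoacetate
Product: 19 C5 tert-butoxycarbonylmethyl ketone (C5 side chain trans to the C6 CH2OTIPS group)
Conditions: LiN(i-Pr)2 (2.2 equiv), THF, −78 °C; then 18, DMPU, −78 → −40 °C
Reagents that add atoms: none
Why: Kinetic enolate alkylation: after the C13 alkoxide forms, the base removes a C5 methylene proton rather than the hindered C9 methine, and the bromoacetate enters anti to the vicinal C6 substituent, which is also the thermodynamic arrangement.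

**Step 11**
Reactants: 19 C5 tert-butoxycarbonylmethyl ketone; 20 (methoxymethyl)triphenylphosphonium chloride
Product: 21 C10 methoxymethylene enol ether (E/Z mixture)
Conditions: 20, KOtBu, THF, 0 °C; then 19, 0 → 40 °C
Reagents that add atoms: none
Why: Wittig methoxymethylenation introduces C20; the ylide does not attack the tert-butyl ester, and reversible enolisation at C5 or C9 returns the favoured configurations.

**Step 12**
Reactants: 21 C10 methoxymethylene enol ether
Product: 22 C10 formyl compound (C10 epimers)
Conditions: 1 M HCl, THF, 25 °C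
Reagents that add atoms: water, O
Why: Enol ether hydrolysis gives the aldehyde; the C10 epimer mixture is inconsequential because C10 is enolised in the next step, and brief dilute acid should spare tert-butyl ester, TIPS ether and the bridgehead alcohol.

**Step 13**
Reactants: 22 C10 formyl compound; 23 methyl acrylate
Product: 24 C10 quaternary aldehyde diester (C20 formyl; C1–C3 methyl propanoate chain cis to H-9 and H-5)
Conditions: 23, KOtBu (0.3 equiv), t-BuOH/THF, 0 °C
Reagents that add atoms: none
Why: Michael addition of the α-branched aldehyde enolate to the acrylate creates quaternary C10; the acceptor approaches anti to both vicinal substituents (C11 on C9, C4 on C5), so C1 lies on the face of H-9 and H-5 and the formyl group on the opposite face, as in the target.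

**Step 14**
Reactants: 24 C10 quaternary aldehyde diester
Product: 25 C20 dimethyl acetal of 24
Conditions: HC(OMe)3, MeOH, pyridinium p-toluenesulfonate (cat.), 40 °C
Reagents that add atoms: trimethyl orthoformate, COC(OC)OC
Why: Acid-catalysed acetalisation masks the non-enolisable aldehyde against the later hydride and chlorite steps; the esters, the silyl ether and the alkene are inert to the weak acid.

**Step 15**
Reactants: 25 C20 dimethyl acetal
Product: 26 ring A β-keto ester (C3 ketone; C4 CO2tBu; keto form drawn)
Conditions: KOtBu (2.5 equiv), THF, 0 → 25 °C; then aq. NH4Cl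
Reagents that add atoms: none
Why: Dieckmann condensation closes ring A 6-exo-trig at C3–C4; the tert-butyl ester can serve as enolate but is too hindered to be acylated, so only C4 attacks the methyl ester, and the trans A/B fusion is already fixed by C5 and C10.

**Step 16**
Reactants: 26 ring A β-keto ester
Product: 27 C4-methylated β-keto ester (C18 methyl cis to H-5; C19 ester cis to C20)
Conditions: MeI, K2CO3, acetone, 25 °C
Reagents that add atoms: iodomethane, CI
Why: C-methylation of the β-keto ester enolate occurs anti to the axial C10 acetal group (1,3-diaxial screening), placing the methyl equatorial and the ester axial, the usual outcome for 3-oxo-4-carboalkoxy rings with an angular substituent; the tertiary alcohol is not deprotonated by carbonate.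

**Step 17**
Reactants: 27 C4-methylated β-keto ester
Product: 28 3-hydroxy ester (3-OH axial; cis to C18)
Conditions: LiBH(s-Bu)3 (2.5 equiv), THF, −78 °C; then H2O
Reagents that add atoms: none
Why: The bulky hydride attacks the C3 ketone along the equatorial trajectory, as with 4,4-disubstituted 3-ketones, giving the axial alcohol; acetal and tert-butyl ester are not reduced.

**Step 18**
Reactants: 28 3-hydroxy ester
Product: 29 C7 primary alcohol (triol)
Conditions: Bu4NF, AcOH, THF, 25 °C
Reagents that add atoms: none
Why: Fluoride cleaves the primary TIPS ether, and acetic acid buffering guards the β-hydroxy ester against retro-aldol opening of ring A.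

**Step 19**
Reactants: 29 C7 primary alcohol
Product: 30 C7 aldehyde
Conditions: 2,2,6,6-tetramethylpiperidin-1-oxyl (cat.), PhI(OAc)2, CH2Cl2, 25 °C
Reagents that add atoms: none
Why: The oxoammonium oxidation is selective for the primary alcohol over the hindered secondary C3–OH and the tertiary C13–OH.

**Step 20**
Reactants: 30 C7 aldehyde
Product: 31 C7 acid (C19 tert-butyl ester; C20 dimethyl acetal)
Conditions: NaClO2, NaH2PO4, 2-methylbut-2-ene, t-BuOH/H2O, 0 → 25 °C
Reagents that add atoms: sodium chlorite, [Na+].[O-]Cl=O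
Why: Pinnick oxidation gives the acid at about pH 4 without epimerising C6; the scavenger removes HOCl before it reaches the C16=C17 alkene, and C20 stays masked.

**Step 21**
Reactants: 31 C7 acid
Product: 32 CNP0236431.1 (3,13-dihydroxy-20-oxogibberell-16-ene-7,19-dioic acid)
Conditions: 85% aq. H3PO4, toluene, 25 °C
Reagents that add atoms: water, O
Why: The mild aqueous acid cleaves the tert-butyl ester by alkyl–oxygen fission and hydrolyses the dimethyl acetal in one operation, and is chosen weak enough to spare the 13-hydroxy-16-ene unit; the product may close reversibly to the C19/C20 lactol.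

**Compound list**
1 | 1,4-dioxaspiro[4.4]nonan-7-one | O=C1CCC2(C1)OCCO2 | starting material
2 | (R)-1-amino-2-(methoxymethyl)pyrrolidine (RAMP) | COC[C@H]1CCCN1N | starting material
3 | RAMP hydrazone of 1 (C=N geometry not defined) | COC[C@H]1CCCN1N=C1CCC2(C1)OCCO2 | intermediate
4 | (triisopropylsilyloxy)methyl chloride | ClCO[Si](C(C)C)(C(C)C)C(C)C | starting material
5 | RAMP hydrazone of ketone 6 (ring centre as in 6; C=N geometry not defined) | COC[C@H]1CCCN1N=C1CC2(OCCO2)C[C@@H]1CO[Si](C(C)C)(C(C)C)C(C)C | intermediate
6 | (R)-8-[(triisopropylsilyloxy)methyl]-1,4-dioxaspiro[4.4]nonan-7-one | O=C1CC2(OCCO2)C[C@@H]1CO[Si](C(C)C)(C(C)C)C(C)C | intermediate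
7 | propargyl bromide | C#CCBr | starting material
8 | (8R)-7-(prop-2-yn-1-yl)-8-[(triisopropylsilyloxy)methyl]-1,4-dioxaspiro[4.4]nonan-7-ol (C7 epimers) | C#CCC1(O)CC2(OCCO2)C[C@@H]1CO[Si](C(C)C)(C(C)C)C(C)C | intermediate
9 | (4R)-3-hydroxy-3-(prop-2-yn-1-yl)-4-[(triisopropylsilyloxy)methyl]cyclopentan-1-one (C3 epimers) | O=C1CC(O)(CC#C)[C@@H](CO[Si](C(C)C)(C(C)C)C(C)C)C1 | intermediate
10 | (S)-3-(prop-2-yn-1-yl)-4-[(triisopropylsilyloxy)methyl]cyclopent-2-en-1-one | O=C1C=C(CC#C)[C@@H](CO[Si](C(C)C)(C(C)C)C(C)C)C1 | intermediate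
11 | (E)-1-(dimethylamino)-3-(tert-butyldimethylsilyloxy)buta-1,3-diene | C=C(O[Si](C)(C)C(C)(C)C)/C=C/N(C)C | starting material
12 | endo cycloadduct: C11 dimethylamino, C12=C13 silyl enol ether, C10 ketone; NMe2 cis to C10 | CC(C)(C)[Si](C)(C)OC1=C[C@@H](N(C)C)[C@H]2C(=O)C[C@H](CO[Si](C(C)C)(C(C)C)C(C)C)[C@@]2(CC#C)C1 | intermediate
13 | β-amino diketone: C11 dimethylamino, C13 and C10 ketones | O=C1C[C@@H](N(C)C)[C@H]2C(=O)C[C@H](CO[Si](C(C)C)(C(C)C)C(C)C)[C@@]2(CC#C)C1 | intermediate
14 | cis-fused enedione: ring B C10 ketone, ring C C11=C12–C13=O, C8 propargyl cis to H-9 and to C6 CH2OTIPS | O=C1C=C[C@H]2C(=O)C[C@H](CO[Si](C(C)C)(C(C)C)C(C)C)[C@@]2(CC#C)C1 | intermediate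
15 | hydroxy ketone: C10–OH (cis to C11), saturated C13 ketone, C8 propargyl | O=C1CC[C@H]2[C@@H](O)C[C@H](CO[Si](C(C)C)(C(C)C)C(C)C)[C@@]2(CC#C)C1 | intermediate
16 | tricyclic diol (rings B, C, D): C10–OH, bridgehead C13–OH, C16=C17 methylene, C6 CH2OTIPS | C=C1C[C@]23C[C@@]1(O)CC[C@H]2[C@@H](O)C[C@@H]3CO[Si](C(C)C)(C(C)C)C(C)C | intermediate
17 | tricyclic C10 ketone: bridgehead C13–OH, C16=C17 methylene, C6 CH2OTIPS | C=C1C[C@]23C[C@@]1(O)CC[C@H]2C(=O)C[C@@H]3CO[Si](C(C)C)(C(C)C)C(C)C | intermediate
18 | tert-butyl bromoacetate | CC(C)(C)OC(=O)CBr | starting material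
19 | C5 tert-butoxycarbonylmethyl ketone: C5 side chain trans to C6 CH2OTIPS | C=C1C[C@]23C[C@@]1(O)CC[C@H]2C(=O)[C@@H](CC(=O)OC(C)(C)C)[C@@H]3CO[Si](C(C)C)(C(C)C)C(C)C | intermediate
20 | (methoxymethyl)triphenylphosphonium chloride | COC[P+](c1ccccc1)(c1ccccc1)c1ccccc1.[Cl-] | starting material
21 | C10 methoxymethylene enol ether (E/Z) | C=C1C[C@]23C[C@@]1(O)CC[C@H]2C(=COC)[C@@H](CC(=O)OC(C)(C)C)[C@@H]3CO[Si](C(C)C)(C(C)C)C(C)C | intermediate
22 | C10 formyl compound (C10 epimers) | C=C1C[C@]23C[C@@]1(O)CC[C@H]2C(C=O)[C@@H](CC(=O)OC(C)(C)C)[C@@H]3CO[Si](C(C)C)(C(C)C)C(C)C | intermediate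
23 | methyl acrylate | C=CC(=O)OC | starting material
24 | C10 quaternary aldehyde diester: C20 formyl trans to H-9 and H-5, methyl propanoate chain (C1–C3) cis to them, tert-butyl acetate chain on C5 | C=C1C[C@]23C[C@@]1(O)CC[C@H]2[C@](C=O)(CCC(=O)OC)[C@@H](CC(=O)OC(C)(C)C)[C@@H]3CO[Si](C(C)C)(C(C)C)C(C)C | intermediate
25 | C20 dimethyl acetal of 24 | C=C1C[C@]23C[C@@]1(O)CC[C@H]2[C@](C(OC)OC)(CCC(=O)OC)[C@@H](CC(=O)OC(C)(C)C)[C@@H]3CO[Si](C(C)C)(C(C)C)C(C)C | intermediate
26 | ring A β-keto ester: C3 ketone, C4 CO2tBu equatorial (keto form), trans A/B fusion | C=C1C[C@]23C[C@@]1(O)CC[C@H]2[C@]1(C(OC)OC)CCC(=O)[C@H](C(=O)OC(C)(C)C)[C@H]1[C@@H]3CO[Si](C(C)C)(C(C)C)C(C)C | intermediate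
27 | C4-methylated β-keto ester: C18 methyl cis to H-5, C19 ester cis to C20 | C=C1C[C@]23C[C@@]1(O)CC[C@H]2[C@]1(C(OC)OC)CCC(=O)[C@@](C)(C(=O)OC(C)(C)C)[C@H]1[C@@H]3CO[Si](C(C)C)(C(C)C)C(C)C | intermediate
28 | 3-hydroxy ester: axial 3-OH cis to C18 | C=C1C[C@]23C[C@@]1(O)CC[C@H]2[C@]1(C(OC)OC)CC[C@H](O)[C@@](C)(C(=O)OC(C)(C)C)[C@H]1[C@@H]3CO[Si](C(C)C)(C(C)C)C(C)C | intermediate
29 | C7 primary alcohol (3,7,13-triol) | C=C1C[C@]23C[C@@]1(O)CC[C@H]2[C@]1(C(OC)OC)CC[C@H](O)[C@@](C)(C(=O)OC(C)(C)C)[C@H]1[C@@H]3CO | intermediate
30 | C7 aldehyde | C=C1C[C@]23C[C@@]1(O)CC[C@H]2[C@]1(C(OC)OC)CC[C@H](O)[C@@](C)(C(=O)OC(C)(C)C)[C@H]1[C@@H]3C=O | intermediate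
31 | C7 acid with C19 tert-butyl ester and C20 dimethyl acetal | C=C1C[C@]23C[C@@]1(O)CC[C@H]2[C@]1(C(OC)OC)CC[C@H](O)[C@@](C)(C(=O)OC(C)(C)C)[C@H]1[C@@H]3C(=O)O | intermediate
32 | CNP0236431.1, 3,13-dihydroxy-20-oxogibberell-16-ene-7,19-dioic acid | C=C1C[C@]23C[C@@]1(O)CC[C@H]2[C@]1(C=O)CC[C@H](O)[C@@](C)(C(=O)O)[C@H]1[C@@H]3C(=O)O | target

Total step count: 21. Longest linear sequence: 21 steps (1 → 32).

**Steps most likely to fail**

Step 6. The cycloaddition at the fully substituted β-carbon may be too slow even under pressure, so that diene decomposition or amine-induced propargyl-to-allenyl isomerisation of the enone takes over. Fallback, from 10: a TiCl4-promoted Mukaiyama–Michael addition of (E)-1-methoxy-3-(trimethylsilyloxy)buta-1,3-diene (CH2Cl2, −78 °C) activates the enone instead of relying on diene nucleophilicity. It should form C8–C14 anti to the C6 side chain and give, after aqueous work-up, the open-chain β-methoxy enone F1. KOtBu in THF then closes ring C by 6-endo addition of the C9 enolate to C11 with loss of methanol (only the C9 enolate can cyclise, and the cis fusion is the stable one), returning to 14.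

Step 11. Enolisation of the hindered, doubly α-branched C10 ketone may outrun olefination, so that starting ketone is recovered. Fallback, from 19: Corey–Chaykovsky reaction with the smaller dimethylsulfonium methylide (Me3SI, KN(SiMe3)2, THF, 0 °C) gives the C10 spiro-epoxide F2. BF3·OEt2 at −78 °C opens the epoxide at C10 and a hydride shift (Meinwald rearrangement) delivers aldehyde 22.

Step 13. Conjugate addition at the congested C10 enolate carbon may stall or lose facial selectivity, and base-induced side reactions of the aldehyde may compete. Fallback, from 22: deprotonation with KH and trapping with allyl bromide should give the O-allyl enol ether F3 (with some directly C-allylated material). Heating in toluene at 110 °C transfers the allyl group to C10 intramolecularly by Claisen rearrangement, on the face anti to C11 and C4, giving the α-allyl aldehyde F4. Acetalisation as in step 14 gives the dimethyl acetal F5. Hydroboration with disiamylborane and oxidative work-up, selective for the monosubstituted alkene over the C16=C17 methylene, gives the primary alcohol F6. Oxidation (oxoammonium/PhI(OAc)2, then NaClO2) gives the acid F7, and Me3SiCHN2 in MeOH gives the methyl ester 25.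

**Further compounds**
F1 | step 6 | 3-[(E)-4-methoxy-2-oxobut-3-en-1-yl]-3-(prop-2-yn-1-yl)-4-[(triisopropylsilyloxy)methyl]cyclopentan-1-one, C6 and C8 as in 14 | O=C1C[C@H](CO[Si](C(C)C)(C(C)C)C(C)C)[C@@](CC#C)(CC(=O)/C=C/OC)C1
F2 | step 11 | C10 spiro-epoxide of 19 (epoxide carbon not defined) | C=C1C[C@]23C[C@@]1(O)CC[C@H]2C1(CO1)[C@@H](CC(=O)OC(C)(C)C)[C@@H]3CO[Si](C(C)C)(C(C)C)C(C)C
F3 | step 13 | C10 allyloxymethylene enol ether (E/Z) | C=C1C[C@]23C[C@@]1(O)CC[C@H]2C(=COCC=C)[C@@H](CC(=O)OC(C)(C)C)[C@@H]3CO[Si](C(C)C)(C(C)C)C(C)C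
F4 | step 13 | C10 allyl aldehyde, allyl cis to H-9 and H-5 | C=C1C[C@]23C[C@@]1(O)CC[C@H]2[C@](C=O)(CC=C)[C@@H](CC(=O)OC(C)(C)C)[C@@H]3CO[Si](C(C)C)(C(C)C)C(C)C
F5 | step 13 | C20 dimethyl acetal of F4 | C=C1C[C@]23C[C@@]1(O)CC[C@H]2[C@](C(OC)OC)(CC=C)[C@@H](CC(=O)OC(C)(C)C)[C@@H]3CO[Si](C(C)C)(C(C)C)C(C)C
F6 | step 13 | C3 primary alcohol (3-hydroxypropyl chain on C10) | C=C1C[C@]23C[C@@]1(O)CC[C@H]2[C@](C(OC)OC)(CCCO)[C@@H](CC(=O)OC(C)(C)C)[C@@H]3CO[Si](C(C)C)(C(C)C)C(C)C
F7 | step 13 | C3 carboxylic acid (2-carboxyethyl chain on C10) | C=C1C[C@]23C[C@@]1(O)CC[C@H]2[C@](C(OC)OC)(CCC(=O)O)[C@@H](CC(=O)OC(C)(C)C)[C@@H]3CO[Si](C(C)C)(C(C)C)C(C)C
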